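**Plan**
- Retrosynthetic cuts, in order: the acetate; C8–C17 (carboxyl from the Δ7 enol triflate of an 8-ketone); C9–C11 (α′-alkylation of a Δ6-en-8-one with an E-homoallylic iodide); C1–C10 and C2–C3 together (ring A, with acrolein as the C1–C2 unit); C4–C5 (Claisen), back to toluene cis-dihydrodiol.
- Enabling feature: in the ring B aldehyde 6 the methyl-bearing alkene carbon C10 and the non-enolisable aldehyde C3 (on the gem-dimethyl carbon C4) are both attached through C5, so a tertiary C10 radical and a two-carbon acceptor close the six-membered ring A in one operation.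
- Forward order: ring B from the chiral pool; the C4 quaternary aldehyde by [3,3] shift; ring A by annulation; removal of the helpers (C2 formyl, C3 hydroxyl, C8 silyloxy); side chain at C9; carboxyl at C8; acetate.
- Stereochemistry: C5 by suprafacial Claisen transfer from the C9 carbinol of diol 1; C10 by radical addition anti to the C5 substituent and to the axial C8 silyloxy group; C9 by equilibration next to the C8 ketone; 13E by syn-carboalumination.

Key step: step 4

Remark: ring atoms carry labdane numbers throughout, also in the monocyclic intermediates (ring A = C1–C5 and C10; ring B = C5–C10; C20 = methyl on C10; C17 = carboxyl carbon on C8; side chain C11–C16). β is the face of the C10 methyl group and α the face of H-5. Diol 1 and iodide 4 are assumed to be purchasable. The SMILES of 9, 10 and 24 leave open the centers that form as mixtures and are removed or equilibrated later. The equatorial 9β side chain is assumed to be the more stable epimer of ketone 26, as in the natural series.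

Step 1
Reactants: 1 (1S,2R)-3-methylcyclohexa-3,5-diene-1,2-diol (toluene cis-dihydrodiol)
Product: 2 (1S,2R)-3-methylcyclohex-3-ene-1,2-diol
Conditions: KO2CN=NCO2K, AcOH, MeOH, 0 °C to rt
Reagents that add atoms: none
Why: Diimide generated in the flask should reduce the disubstituted C6=C7 alkene of the diene and leave the trisubstituted methyl-bearing alkene (diimide reduction); no stereocenter is touched.

Step 2
Reactants: 2 (1S,2R)-3-methylcyclohex-3-ene-1,2-diol
Product: 3 (1R,6S)-2-methyl-6-[(triisopropylsilyl)oxy]cyclohex-2-en-1-ol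
Conditions: i-Pr3SiCl, imidazole, DMAP (cat.), DMF, rt
Reagents that add atoms: chlorotriisopropylsilane, CC(C)[Si](Cl)(C(C)C)C(C)C
Why: Selective silyl ether formation at the homoallylic C8 hydroxyl is expected because the allylic C9 hydroxyl is flanked by the methyl-bearing sp2 carbon; the bulky triisopropylsilyl group is chosen because it resists 1,2-migration under base and has no activated C–H near C10.

Step 3
Reactants: 3 (1R,6S)-2-methyl-6-[(triisopropylsilyl)oxy]cyclohex-2-en-1-ol; 4 1-iodo-2-methylprop-1-ene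
Product: 6 2-methyl-2-{(1R,4S)-2-methyl-4-[(triisopropylsilyl)oxy]cyclohex-2-en-1-yl}propanal, via allyl vinyl ether 5 (not isolated)
Conditions: CuI (10 mol%), 3,4,7,8-tetramethyl-1,10-phenanthroline (20 mol%), Cs2CO3, 4 (1.5 equiv), o-xylene, 90 °C then 135 °C
Reagents that add atoms: none
Why: Copper-catalysed C–O coupling of the allylic alcohol with the vinyl iodide (Ullmann-type vinylation) gives ether 5, which undergoes Claisen rearrangement on further heating; the C4–C5 bond forms suprafacially on the β face that carried the C9–O bond, so the carbinol configuration is transferred to C5 while the quaternary C4 aldehyde and the C9=C10 alkene are created.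

Step 4
Reactants: 6 2-methyl-2-{(1R,4S)-2-methyl-4-[(triisopropylsilyl)oxy]cyclohex-2-en-1-yl}propanal; 7 acrolein
Product: 9 3-hydroxy-4,4,10β-trimethyl-8β-[(triisopropylsilyl)oxy]-5αH-decalin-2-carbaldehyde (trans-fused; C2/C3 open), via iron enolate 8 (not isolated)
Conditions: Fe(acac)3 (30 mol%), PhSiH3 (2.5 equiv), 7 (3 equiv, slow addition), EtOH/(CH2OH)2, 60 °C
Reagents that add atoms: none
Why: The iron hydride formed from Fe(acac)3 and PhSiH3 transfers a hydrogen atom to C9 of the electron-rich trisubstituted alkene (Markovnikov MHAT), the tertiary C10 radical adds to the CH2 terminus of acrolein (Giese addition, bond C1–C10), and the α-formyl radical is reduced by divalent iron to enolate 8, which adds to the non-enolisable C3 aldehyde (aldol, bond C2–C3) with return of trivalent iron. The closest known reaction type is the MHAT-initiated radical conjugate addition–aldol (radical–polar crossover) annulation of γ,δ-unsaturated aldehydes with enals and enones. Ring A closes in the aldol event as a 6-(enolexo)-exo-trig cyclisation through a chair in which the C10–C1 and C5–C4 bonds are both equatorial on ring B, which gives the trans-decalin. The quaternary stereocenter C10 is set in the radical addition: acrolein should approach the planar radical on the α face, anti to the bulky β substituent on the adjacent C5 and away from the β-oriented C8 silyloxy group that is 1,3-diaxial to a β approach, so the methyl group ends β; C2 and C3 arise as a mixture and are removed in steps 5 to 7. The step needs hydrogen atom transfer to the ring alkene in preference to acrolein, and ring closure faster than protonation of the enolate; the ring alkene is the only electron-rich olefin, acrolein is added slowly in excess, and the aldehyde has no α-hydrogen and is placed for six-membered ring closure.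

Step 5
Reactants: 9 3-hydroxy-4,4,10β-trimethyl-8β-[(triisopropylsilyl)oxy]-5αH-decalin-2-carbaldehyde
Product: 11 4,4,10β-trimethyl-8β-[(triisopropylsilyl)oxy]-5αH-decal-2-ene-2-carbaldehyde, via mesylate 10 (not isolated)
Conditions: MsCl, Et3N, CH2Cl2, 0 °C; then DBU, rt
Reagents that add atoms: none
Why: Mesylation of the β-hydroxyl and E1cB elimination through the aldehyde enolate should give the conjugated enal (aldol-type dehydration), which erases both unneeded stereocenters; any retro-aldol material re-closes to the same enal.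

Step 6
Reactants: 11 4,4,10β-trimethyl-8β-[(triisopropylsilyl)oxy]-5αH-decal-2-ene-2-carbaldehyde
Product: 12 4,4,10β-trimethyl-8β-[(triisopropylsilyl)oxy]-5αH-decal-2-ene
Conditions: RhCl3·3H2O (5 mol%), dppp (10 mol%), diglyme, 160 °C
Reagents that add atoms: none
Why: Rhodium-catalysed decarbonylation of the α,β-unsaturated aldehyde (Tsuji–Wilkinson type: formyl C–H insertion, CO extrusion, C–H reductive elimination) should leave the ring A alkene, whose exact position does not matter because it is hydrogenated next.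

Step 7
Reactants: 12 4,4,10β-trimethyl-8β-[(triisopropylsilyl)oxy]-5αH-decal-2-ene
Product: 14 4,4,10β-trimethyl-5αH-decalin-8β-ol, via saturated silyl ether 13 (not isolated)
Conditions: H2 (1 atm), Pd/C, MeOH/EtOAc, rt; then HCl, MeOH, 60 °C
Reagents that add atoms: none
Why: Heterogeneous hydrogenation saturates the disubstituted ring A alkene and the acid added afterwards cleaves the silyl ether by methanolysis; no stereocenter is formed and the skeleton carries no acid-sensitive group at this stage.

Step 8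
Reactants: 14 4,4,10β-trimethyl-5αH-decalin-8β-ol
Product: 16 4,4,10β-trimethyl-5αH-decal-6-en-8-one, via ketone 15 (not isolated)
Conditions: IBX (4 equiv), DMSO/fluorobenzene, 65 to 80 °C
Reagents that add atoms: none
Why: IBX oxidises the axial alcohol to ketone 15 and then dehydrogenates it through its enol (IBX dehydrogenation); unsaturation can only develop toward C7/C6 because C10 is quaternary, so the Δ6-enone should form regiospecifically.

Step 9
Reactants: 17 tert-butyl(but-3-yn-1-yloxy)dimethylsilane
Product: 19 (E)-5-[(tert-butyldimethylsilyl)oxy]-3-methylpent-2-en-1-ol, via alkenylalane 18 (not isolated)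
Conditions: AlMe3, Cp2ZrCl2 (20 mol%), CH2Cl2, 0 °C to rt; then n-BuLi, THF, −78 °C; (CH2O)n, −78 °C to rt
Reagents that add atoms: trimethylaluminium, C[Al](C)C; paraformaldehyde (as formaldehyde), C=O
Why: Zirconium-catalysed carboalumination (Negishi) adds methyl and aluminium syn across the terminal alkyne with methyl on the internal carbon, and the derived alanate is hydroxymethylated with retention, so the 13E trisubstituted alkene is fixed.

Step 10
Reactants: 19 (E)-5-[(tert-butyldimethylsilyl)oxy]-3-methylpent-2-en-1-ol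
Product: 20 (E)-5-[(tert-butyldimethylsilyl)oxy]-1-[(tert-butyldiphenylsilyl)oxy]-3-methylpent-2-ene
Conditions: t-BuPh2SiCl, imidazole, DMF, rt
Reagents that add atoms: tert-butyl(chloro)diphenylsilane, CC(C)(C)[Si](Cl)(c1ccccc1)c1ccccc1
Why: Standard silylation of the primary allylic alcohol installs the more robust of two differentiable silyl ethers.

Step 11
Reactants: 20 (E)-5-[(tert-butyldimethylsilyl)oxy]-1-[(tert-butyldiphenylsilyl)oxy]-3-methylpent-2-ene
Product: 21 (E)-5-[(tert-butyldiphenylsilyl)oxy]-3-methylpent-3-en-1-ol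
Conditions: PPTS (cat.), MeOH, rt
Reagents that add atoms: none
Why: Mild acid methanolysis cleaves the primary tert-butyldimethylsilyl ether much faster than the tert-butyldiphenylsilyl ether (selective desilylation).

Step 12
Reactants: 21 (E)-5-[(tert-butyldiphenylsilyl)oxy]-3-methylpent-3-en-1-ol
Product: 22 (E)-tert-butyl[(5-iodo-3-methylpent-2-en-1-yl)oxy]diphenylsilane
Conditions: I2, PPh3, imidazole, CH2Cl2, 0 °C
Reagents that add atoms: iodine, II
Why: Appel-type iodination converts the primary homoallylic alcohol into the iodide by SN2 displacement of the oxyphosphonium group, without touching the alkene geometry.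

Step 13
Reactants: 16 4,4,10β-trimethyl-5αH-decal-6-en-8-one; 22 (E)-tert-butyl[(5-iodo-3-methylpent-2-en-1-yl)oxy]diphenylsilane
Product: 24 9-{(E)-5-[(tert-butyldiphenylsilyl)oxy]-3-methylpent-3-en-1-yl}-4,4,10β-trimethyl-5αH-decal-6-en-8-one (C9 epimers), via lithium dienolate 23 (not isolated)
Conditions: LiN(i-Pr)2, THF, −78 °C; then 22 (1.5 equiv), DMPU, −78 to −20 °C
Reagents that add atoms: none
Why: Kinetic deprotonation of the enone occurs at the α′ carbon C9 (cross-conjugated dienolate 23) and SN2 alkylation with the primary iodide forms C9–C11; attack anti to the axial C10 methyl should give mainly the axial 9α-alkyl epimer, which is corrected in step 14.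

Step 14
Reactants: 24 9-{(E)-5-[(tert-butyldiphenylsilyl)oxy]-3-methylpent-3-en-1-yl}-4,4,10β-trimethyl-5αH-decal-6-en-8-one
Product: 26 15-[(tert-butyldiphenylsilyl)oxy]-17-norlabd-13(E)-en-8-one (9α-H), via lithium enolate 25 (not isolated)
Conditions: LiBH(s-Bu)3, THF, −78 °C; then NaOMe (cat.), MeOH, rt
Reagents that add atoms: none
Why: The hindered borohydride delivers hydride to C6 (conjugate reduction of a β-unsubstituted cyclohexenone) and methoxide then equilibrates the ketone through its C8–C9 enolate, which should place the side chain equatorial (9β, H-9 α) on the trans-decalin.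

Step 15
Reactants: 26 15-[(tert-butyldiphenylsilyl)oxy]-17-norlabd-13(E)-en-8-one
Product: 28 15-[(tert-butyldiphenylsilyl)oxy]-17-norlabda-7,13(E)-dien-8-yl trifluoromethanesulfonate, via potassium enolate 27 (not isolated)
Conditions: KN(SiMe3)2, THF, −78 °C; then PhNTf2, −78 to 0 °C
Reagents that add atoms: N-phenylbis(trifluoromethanesulfonimide), O=S(=O)(N(c1ccccc1)S(=O)(=O)C(F)(F)F)C(F)(F)F
Why: Kinetic deprotonation takes place at the C7 methylene and not at the tertiary C9 next to the quaternary C10, and O-sulfonylation of enolate 27 gives the Δ7 enol triflate without epimerising C9.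

Step 16
Reactants: 28 15-[(tert-butyldiphenylsilyl)oxy]-17-norlabda-7,13(E)-dien-8-yl trifluoromethanesulfonate
Product: 29 15-[(tert-butyldiphenylsilyl)oxy]labda-7,13(E)-dien-17-oic acid
Conditions: Pd(OAc)2 (5 mol%), dppf (10 mol%), CO (1 atm), H2O, Et3N, DMF, 60 °C
Reagents that add atoms: carbon monoxide, [C-]#[O+]; water, O
Why: Oxidative addition of zerovalent palladium to the vinyl triflate, CO insertion and hydrolysis of the acylpalladium species (hydroxycarbonylation) install the C17 carboxyl on C8 with the C7=C8 alkene already in place.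

Step 17
Reactants: 29 15-[(tert-butyldiphenylsilyl)oxy]labda-7,13(E)-dien-17-oic acid
Product: 30 15-hydroxylabda-7,13(E)-dien-17-oic acid
Conditions: Bu4NF (2.5 equiv), THF, rt; NH4Cl (aq)
Reagents that add atoms: none
Why: Fluoride cleaves the silyl ether (desilylation) under conditions that leave the conjugated acid and both alkenes untouched.

Step 18
Reactants: 30 15-hydroxylabda-7,13(E)-dien-17-oic acid
Product: 32 (5S,9R,10S)-15-acetoxylabda-7,13(E)-dien-17-oic acid (CNP0395334.2), via mixed anhydride 31 (not isolated)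
Conditions: Ac2O, pyridine, DMAP (cat.), CH2Cl2, 0 °C to rt; then H2O/THF
Reagents that add atoms: acetic anhydride, CC(=O)OC(C)=O
Why: DMAP-catalysed acetylation esterifies the primary allylic alcohol, and the mixed anhydride 31 formed at the carboxyl group is hydrolysed back to the acid in the aqueous stage.

**Compound list**
1 | (1S,2R)-3-methylcyclohexa-3,5-diene-1,2-diol | O[C@H]1C=CC=C(C)[C@H]1O | starting material
2 | (1S,2R)-3-methylcyclohex-3-ene-1,2-diol | O[C@H]1CCC=C(C)[C@H]1O | intermediate
3 | (1R,6S)-2-methyl-6-[(triisopropylsilyl)oxy]cyclohex-2-en-1-ol | CC(C)[Si](C(C)C)(C(C)C)O[C@H]1CCC=C(C)[C@H]1O | intermediate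
4 | 1-iodo-2-methylprop-1-ene | CC(C)=CI | starting material
5 | triisopropyl{[(1S,2R)-3-methyl-2-(2-methylprop-1-enyloxy)cyclohex-3-en-1-yl]oxy}silane | CC(C)[Si](C(C)C)(C(C)C)O[C@H]1CCC=C(C)[C@H]1OC=C(C)C | intermediate
6 | 2-methyl-2-{(1R,4S)-2-methyl-4-[(triisopropylsilyl)oxy]cyclohex-2-en-1-yl}propanal | CC(C)[Si](C(C)C)(C(C)C)O[C@H]1CC[C@@H](C(C)(C)C=O)C(C)=C1 | intermediate
7 | acrolein | C=CC=O | starting material
8 | iron-bound C2 enolate of the Giese adduct (C10 quaternary; drawn as the enolate anion) | CC(C)[Si](C(C)C)(C(C)C)O[C@H]1CC[C@@H](C(C)(C)C=O)[C@](C)(CC=C[O-])C1 | intermediate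
9 | 3-hydroxy-4,4,10β-trimethyl-8β-[(triisopropylsilyl)oxy]-5αH-decalin-2-carbaldehyde (C2/C3 open) | CC(C)[Si](C(C)C)(C(C)C)O[C@H]1CC[C@H]2C(C)(C)C(O)C(C=O)C[C@]2(C)C1 | intermediate
10 | 3-O-methanesulfonate of 9 | CC(C)[Si](C(C)C)(C(C)C)O[C@H]1CC[C@H]2C(C)(C)C(OS(C)(=O)=O)C(C=O)C[C@]2(C)C1 | intermediate
11 | 4,4,10β-trimethyl-8β-[(triisopropylsilyl)oxy]-5αH-decal-2-ene-2-carbaldehyde | CC(C)[Si](C(C)C)(C(C)C)O[C@H]1CC[C@H]2C(C)(C)C=C(C=O)C[C@]2(C)C1 | intermediate
12 | 4,4,10β-trimethyl-8β-[(triisopropylsilyl)oxy]-5αH-decal-2-ene | CC(C)[Si](C(C)C)(C(C)C)O[C@H]1CC[C@H]2C(C)(C)C=CC[C@]2(C)C1 | intermediate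
13 | 4,4,10β-trimethyl-8β-[(triisopropylsilyl)oxy]-5αH-decalin | CC(C)[Si](C(C)C)(C(C)C)O[C@H]1CC[C@H]2C(C)(C)CCC[C@]2(C)C1 | intermediate
14 | 4,4,10β-trimethyl-5αH-decalin-8β-ol | O[C@H]1CC[C@H]2C(C)(C)CCC[C@]2(C)C1 | intermediate
15 | 4,4,10β-trimethyl-5αH-decalin-8-one | O=C1CC[C@H]2C(C)(C)CCC[C@]2(C)C1 | intermediate
16 | 4,4,10β-trimethyl-5αH-decal-6-en-8-one | O=C1C=C[C@H]2C(C)(C)CCC[C@]2(C)C1 | intermediate
17 | tert-butyl(but-3-yn-1-yloxy)dimethylsilane | C#CCCO[Si](C)(C)C(C)(C)C | starting material
18 | (E)-[4-(tert-butyldimethylsilyloxy)-2-methylbut-1-enyl]dimethylalane | C[Al](C)/C=C(\C)CCO[Si](C)(C)C(C)(C)C | intermediate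
19 | (E)-5-[(tert-butyldimethylsilyl)oxy]-3-methylpent-2-en-1-ol | OC/C=C(\C)CCO[Si](C)(C)C(C)(C)C | intermediate
20 | (E)-5-[(tert-butyldimethylsilyl)oxy]-1-[(tert-butyldiphenylsilyl)oxy]-3-methylpent-2-ene | CC(C)(C)[Si](c1ccccc1)(c1ccccc1)OC/C=C(\C)CCO[Si](C)(C)C(C)(C)C | intermediate
21 | (E)-5-[(tert-butyldiphenylsilyl)oxy]-3-methylpent-3-en-1-ol | CC(C)(C)[Si](c1ccccc1)(c1ccccc1)OC/C=C(\C)CCO | intermediate
22 | (E)-tert-butyl[(5-iodo-3-methylpent-2-en-1-yl)oxy]diphenylsilane | CC(C)(C)[Si](c1ccccc1)(c1ccccc1)OC/C=C(\C)CCI | intermediate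
23 | lithium 6,8-dienolate of 16 | [Li+].[O-]C1=C[C@@]2(C)CCCC(C)(C)[C@@H]2C=C1 | intermediate
24 | 9-{(E)-5-[(tert-butyldiphenylsilyl)oxy]-3-methylpent-3-en-1-yl}-4,4,10β-trimethyl-5αH-decal-6-en-8-one (C9 open) | CC(C)(C)[Si](c1ccccc1)(c1ccccc1)OC/C=C(\C)CCC1C(=O)C=C[C@H]2C(C)(C)CCC[C@]12C | intermediate
25 | lithium Δ7-enolate from conjugate reduction of 24 (C9 open) | [Li+].[O-]C1=CC[C@H]2C(C)(C)CCC[C@]2(C)C1CC/C(C)=C/CO[Si](c1ccccc1)(c1ccccc1)C(C)(C)C | intermediate
26 | 15-[(tert-butyldiphenylsilyl)oxy]-17-norlabd-13(E)-en-8-one (5α-H; 9α-H; 10β-CH3) | CC(C)(C)[Si](c1ccccc1)(c1ccccc1)OC/C=C(\C)CC[C@H]1C(=O)CC[C@H]2C(C)(C)CCC[C@]12C | intermediate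
27 | potassium Δ7-enolate of 26 | [K+].[O-]C1=CC[C@H]2C(C)(C)CCC[C@]2(C)[C@H]1CC/C(C)=C/CO[Si](c1ccccc1)(c1ccccc1)C(C)(C)C | intermediate
28 | 15-[(tert-butyldiphenylsilyl)oxy]-17-norlabda-7,13(E)-dien-8-yl trifluoromethanesulfonate | CC(C)(C)[Si](c1ccccc1)(c1ccccc1)OC/C=C(\C)CC[C@H]1C(OS(=O)(=O)C(F)(F)F)=CC[C@H]2C(C)(C)CCC[C@]12C | intermediate
29 | 15-[(tert-butyldiphenylsilyl)oxy]labda-7,13(E)-dien-17-oic acid | CC(C)(C)[Si](c1ccccc1)(c1ccccc1)OC/C=C(\C)CC[C@H]1C(C(=O)O)=CC[C@H]2C(C)(C)CCC[C@]12C | intermediate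
30 | 15-hydroxylabda-7,13(E)-dien-17-oic acid | OC/C=C(\C)CC[C@H]1C(C(=O)O)=CC[C@H]2C(C)(C)CCC[C@]12C | intermediate
31 | mixed acetic anhydride of 32 | CC(=O)OC/C=C(\C)CC[C@H]1C(C(=O)OC(C)=O)=CC[C@H]2C(C)(C)CCC[C@]12C | intermediate
32 | (5S,9R,10S)-15-acetoxylabda-7,13(E)-dien-17-oic acid | CC(=O)OC/C=C(\C)CC[C@H]1C(C(=O)O)=CC[C@H]2C(C)(C)CCC[C@]12C | target

Total step count: 18. Longest linear sequence: 14 steps (steps 1 to 8 and 13 to 18, from diol 1); the side-chain iodide 22 takes 4 steps (9 to 12).

**Steps most likely to fail**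

Step 4. The adduct radical or the enolate may be intercepted by hydrogen or proton transfer before ring A closes, acrolein may oligomerise, and the facial preference at C10 may be incomplete. The fallback forms the two bonds in separate operations. From 6, MHAT-initiated Giese addition to methyl acrylate (Fe(acac)3, PhSiH3, EtOH/(CH2OH)2) would give the ester aldehyde F1. LiN(SiMe3)2 in THF at −78 °C would then close ring A by intramolecular ester-enolate aldol addition to the hydroxy ester F2. MsCl/Et3N followed by DBU would give the unsaturated ester F3, i-Bu2AlH the allylic alcohol F4, and MnO2 would return the route to enal 11.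

Step 13. SN2 displacement at the neopentyl-like enolate carbon C9 may be slow, so that E2 elimination of the homoallylic iodide and proton transfer compete. The fallback builds the chain in two stages through a more reactive electrophile and a later alkyl–alkenyl coupling. From 16, the same dienolate would be alkylated with allyl bromide to the allyl enone F5. OsO4 (cat.)/NaIO4 would cleave the terminal alkene to the aldehyde F6, NaBH(OAc)3 would give the primary alcohol F7, and I2/PPh3/imidazole the iodide F8. Zinc insertion (Zn, LiCl, THF) and Pd(PPh3)4-catalysed Negishi coupling with the vinyl iodide (E)-tert-butyl[(3-iodobut-2-en-1-yl)oxy]diphenylsilane F9 (from but-2-yn-1-ol by syn-stannylcupration, iodination and silylation) would return the route to 24 with the E alkene already defined.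

Step 3. Copper-mediated coupling of the hindered secondary allylic alcohol may be slow at the temperature the vinyl iodide tolerates, and base-induced silyl migration from O8 to O9 may divert material. The fallback avoids an alkoxide at O9 and a vinyl ether altogether. From 3, acylation with isobutyryl chloride/pyridine would give the isobutyrate F10. Ireland–Claisen rearrangement (LiN(i-Pr)2, Me3SiCl, THF, −78 °C to reflux, then aqueous acid) would give the acid F11 with the same suprafacial transfer to C5. LiAlH4 would give the neopentyl alcohol F12, and Dess–Martin periodinane would return the route to aldehyde 6.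

**Further compounds**
F1 | step 4 | methyl 3-{(1R,2R,5S)-1-methyl-2-(2-methyl-1-oxopropan-2-yl)-5-[(triisopropylsilyl)oxy]cyclohexyl}propanoate (labdane C10 quaternary, C1 α) | CC(C)[Si](C(C)C)(C(C)C)O[C@H]1CC[C@@H](C(C)(C)C=O)[C@](C)(CCC(=O)OC)C1
F2 | step 4 | methyl 3-hydroxy-4,4,10β-trimethyl-8β-[(triisopropylsilyl)oxy]-5αH-decalin-2-carboxylate (C2/C3 open) | CC(C)[Si](C(C)C)(C(C)C)O[C@H]1CC[C@H]2C(C)(C)C(O)C(C(=O)OC)C[C@]2(C)C1
F3 | step 4 | methyl 4,4,10β-trimethyl-8β-[(triisopropylsilyl)oxy]-5αH-decal-2-ene-2-carboxylate | CC(C)[Si](C(C)C)(C(C)C)O[C@H]1CC[C@H]2C(C)(C)C=C(C(=O)OC)C[C@]2(C)C1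
F4 | step 4 | {4,4,10β-trimethyl-8β-[(triisopropylsilyl)oxy]-5αH-decal-2-en-2-yl}methanol | CC(C)[Si](C(C)C)(C(C)C)O[C@H]1CC[C@H]2C(C)(C)C=C(CO)C[C@]2(C)C1
F5 | step 13 | 9-allyl-4,4,10β-trimethyl-5αH-decal-6-en-8-one (C9 open) | C=CCC1C(=O)C=C[C@H]2C(C)(C)CCC[C@]12C
F6 | step 13 | 2-(4,4,10β-trimethyl-8-oxo-5αH-decal-6-en-9-yl)acetaldehyde (C9 open) | O=CCC1C(=O)C=C[C@H]2C(C)(C)CCC[C@]12C
F7 | step 13 | 9-(2-hydroxyethyl)-4,4,10β-trimethyl-5αH-decal-6-en-8-one (C9 open) | OCCC1C(=O)C=C[C@H]2C(C)(C)CCC[C@]12C
F8 | step 13 | 9-(2-iodoethyl)-4,4,10β-trimethyl-5αH-decal-6-en-8-one (C9 open) | ICCC1C(=O)C=C[C@H]2C(C)(C)CCC[C@]12C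
F9 | step 13 | (E)-tert-butyl[(3-iodobut-2-en-1-yl)oxy]diphenylsilane | CC(C)(C)[Si](c1ccccc1)(c1ccccc1)OC/C=C(\C)I
F10 | step 3 | (1R,6S)-2-methyl-6-[(triisopropylsilyl)oxy]cyclohex-2-en-1-yl 2-methylpropanoate | CC(C)[Si](C(C)C)(C(C)C)O[C@H]1CCC=C(C)[C@H]1OC(=O)C(C)C
F11 | step 3 | 2-methyl-2-{(1R,4S)-2-methyl-4-[(triisopropylsilyl)oxy]cyclohex-2-en-1-yl}propanoic acid | CC(C)[Si](C(C)C)(C(C)C)O[C@H]1CC[C@@H](C(C)(C)C(=O)O)C(C)=C1
F12 | step 3 | 2-methyl-2-{(1R,4S)-2-methyl-4-[(triisopropylsilyl)oxy]cyclohex-2-en-1-yl}propan-1-ol | CC(C)[Si](C(C)C)(C(C)C)O[C@H]1CC[C@@H](C(C)(C)CO)C(C)=C1
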